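The route rests on disconnecting the central benzoate (ring B) at C1–C6 and C3–C4. This exposes ring B as a 6-methyl-2,4-dioxocyclohexane-1-carboxylate whose ketones become the C2 and C4 ring oxygens and whose C6 methyl is the crotonate methyl. One Michael–Claisen annulation between methyl (E)-crotonate and the acetoacetate ester of the ring A phenol thus builds the whole ring B carbocycle with the ring A–ring B ester bond already in place. The precursor is methyl 4-hydroxy-2-methoxy-6-methylbenzoate carrying a 3-oxobutanoyl group on its C4 oxygen. Aromatisation, acylation of the ring B C4 hydroxyl with benzyl-protected everninic acid, methylation of the chelated C2 hydroxyl and debenzylation finish the tridepside.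

Key step: step 5

Remark: the target has no stereocentre; compound 10 is written as its triketo tautomer although it should exist largely as an enol, and its two racemic stereocentres are erased in step 6.

Step 1
Reactants: 1 methyl orsellinate
Product: 2 methyl 4-(benzyloxy)-2-hydroxy-6-methylbenzoate
Conditions: BnBr (1.05 equiv), K2CO3, acetone, reflux
Reagents that add atoms: benzyl bromide, BrCc1ccccc1
Why: The C4 hydroxyl is the more acidic one and is not hydrogen-bonded to the ester carbonyl, so one equivalent of benzyl bromide should alkylate it selectively (Williamson ether synthesis).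

Step 2
Reactants: 2 methyl 4-(benzyloxy)-2-hydroxy-6-methylbenzoate
Product: 3 methyl 4-(benzyloxy)-2-methoxy-6-methylbenzoate
Conditions: MeI, K2CO3, DMF, 50 °C
Reagents that add atoms: iodomethane, CI
Why: With the C4 oxygen blocked, the chelated C2 phenol is the only acidic site and is methylated under more forcing Williamson conditions.

Step 3
Reactants: 3 methyl 4-(benzyloxy)-2-methoxy-6-methylbenzoate
Product: 4 methyl 4-hydroxy-2-methoxy-6-methylbenzoate
Conditions: H2 (1 atm), Pd/C, EtOAc, rt
Reagents that add atoms: none
Why: Catalytic hydrogenolysis cleaves the benzyl aryl ether and leaves the methyl ether and the hindered methyl ester untouched.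

Step 4
Reactants: 4 methyl 4-hydroxy-2-methoxy-6-methylbenzoate, 5 2,2,6-trimethyl-4H-1,3-dioxin-4-one
Product: 7 methyl 2-methoxy-6-methyl-4-(3-oxobutanoyloxy)benzoate, via acetylketene 6 (not isolated)
Conditions: xylene, 135 °C, acetone distilled off
Reagents that add atoms: none
Why: Thermal retro-hetero-Diels–Alder fragmentation of 5 releases acetone and acetylketene, which the phenol oxygen traps to give the aryl acetoacetate (acetoacetylation with a diketene equivalent).

Step 5
Reactants: 7 methyl 2-methoxy-6-methyl-4-(3-oxobutanoyloxy)benzoate, 8 methyl (E)-but-2-enoate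
Product: 10 methyl 2-methoxy-6-methyl-4-{[(1R*,6S*)-6-methyl-2,4-dioxocyclohexane-1-carbonyl]oxy}benzoate (racemic trans isomer), via Michael adduct 9 (not isolated)
Conditions: KOtBu (1.1 equiv), THF, 0 °C then 55 °C; then 1 M HCl, 0 °C
Reagents that add atoms: none
Why: KOtBu converts 7 into its stabilised potassium enolate, whose central carbon adds to the beta carbon of 8 (new C1–C6 bond of ring B) to give 9; proton transfer then forms the methyl ketone enolate, whose terminal carbon attacks the methyl ester (new C3–C4 bond) with loss of methoxide, and deprotonation of the resulting 1,3-dione pulls the sequence to completion. The closest known reaction type is the Michael–Claisen annulation of alkyl acetoacetates with alkyl crotonates that gives dihydroorsellinates. The single ring closes by a 6-(enolendo)-exo-trig Claisen (Dieckmann-type) cyclisation. The stereocentres C1 and C6 are under thermodynamic control, because the acidic C1–H between ketone and ester epimerises, so the trans isomer with both substituents equatorial should prevail as a racemate, and both centres disappear in step 6. The step needs conjugate addition before any C-acylation (acylation first would end in the 2,6-dihydroxy-4-methyl isomer) and needs the aryl ester and the ring A methyl ester to survive. The soft enolate and the poorly acylating alkyl enoate secure the first; the enolate character of both 7 and the product, the hindered base used in only slight excess, and the two ortho substituents flanking the ring A ester secure the second.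

Step 6
Reactants: 10 methyl 2-methoxy-6-methyl-4-{[(1R*,6S*)-6-methyl-2,4-dioxocyclohexane-1-carbonyl]oxy}benzoate
Product: 12 methyl 4-[(2,4-dihydroxy-6-methylbenzoyl)oxy]-2-methoxy-6-methylbenzoate, via bromodione 11 (not isolated)
Conditions: Br2 (1.0 equiv), DMF, 0 °C, then 80 °C
Reagents that add atoms: none
Why: Electrophilic bromination of the enolised 1,3-dione at C3, then loss of HBr and tautomerisation on warming, should give the resorcinol ring (halogenation–dehydrohalogenation aromatisation); the acidic medium spares the aryl ester and both stereocentres vanish.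

Step 7
Reactants: 1 methyl orsellinate
Product: 13 methyl 2-hydroxy-4-methoxy-6-methylbenzoate (methyl everninate)
Conditions: MeI (1.05 equiv), K2CO3, acetone, rt to reflux
Reagents that add atoms: iodomethane, CI
Why: As in step 1, the free and more acidic C4 hydroxyl is alkylated in preference to the chelated C2 hydroxyl (selective Williamson methylation).

Step 8
Reactants: 13 methyl 2-hydroxy-4-methoxy-6-methylbenzoate
Product: 14 methyl 2-(benzyloxy)-4-methoxy-6-methylbenzoate
Conditions: BnBr, K2CO3, DMF, 70 °C
Reagents that add atoms: benzyl bromide, BrCc1ccccc1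
Why: The remaining chelated phenol is benzylated under forcing Williamson conditions, which masks the ring C hydroxyl that must stay unmethylated in step 11.

Step 9
Reactants: 14 methyl 2-(benzyloxy)-4-methoxy-6-methylbenzoate
Product: 15 2-(benzyloxy)-4-methoxy-6-methylbenzoic acid
Conditions: KOH, DMSO/H2O, 90 °C; then aq. HCl
Reagents that add atoms: potassium hydroxide, [K+].[OH-]
Why: Hot hydroxide in aqueous DMSO saponifies the di-ortho-substituted methyl ester, while the benzyl and methyl aryl ethers are inert to base.

Step 10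
Reactants: 15 2-(benzyloxy)-4-methoxy-6-methylbenzoic acid, 12 methyl 4-[(2,4-dihydroxy-6-methylbenzoyl)oxy]-2-methoxy-6-methylbenzoate
Product: 17 methyl 4-[(4-{[2-(benzyloxy)-4-methoxy-6-methylbenzoyl]oxy}-2-hydroxy-6-methylbenzoyl)oxy]-2-methoxy-6-methylbenzoate, via mixed anhydride 16 (not isolated)
Conditions: (CF3CO)2O, toluene, rt
Reagents that add atoms: none
Why: Trifluoroacetic anhydride activates the hindered acid as its acyl trifluoroacetate, which acylates the free ring B C4 hydroxyl while the C2 hydroxyl stays locked in a hydrogen bond to the ester carbonyl (mixed-anhydride depside condensation); the base-free medium avoids acyl migration.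

Step 11
Reactants: 17 methyl 4-[(4-{[2-(benzyloxy)-4-methoxy-6-methylbenzoyl]oxy}-2-hydroxy-6-methylbenzoyl)oxy]-2-methoxy-6-methylbenzoate
Product: 18 methyl 4-[(4-{[2-(benzyloxy)-4-methoxy-6-methylbenzoyl]oxy}-2-methoxy-6-methylbenzoyl)oxy]-2-methoxy-6-methylbenzoate
Conditions: MeI, K2CO3, anhydrous acetone, reflux
Reagents that add atoms: iodomethane, CI
Why: The only free phenol, the chelated ring B C2 hydroxyl, is methylated under anhydrous Williamson conditions, and both aryl ester carbonyls are shielded by two ortho substituents on their acyl rings.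

Step 12
Reactants: 18 methyl 4-[(4-{[2-(benzyloxy)-4-methoxy-6-methylbenzoyl]oxy}-2-methoxy-6-methylbenzoyl)oxy]-2-methoxy-6-methylbenzoate
Product: 19 methyl 4-[(4-{[2-hydroxy-4-methoxy-6-methylbenzoyl]oxy}-2-methoxy-6-methylbenzoyl)oxy]-2-methoxy-6-methylbenzoate (CNP0362907.0)
Conditions: H2 (1 atm), Pd/C, EtOAc, rt
Reagents that add atoms: none
Why: Hydrogenolysis of the benzyl aryl ether frees the ring C C2 hydroxyl, and aryl esters and methyl ethers are stable to hydrogen over Pd/C.

Compound list
1 | methyl orsellinate (methyl 2,4-dihydroxy-6-methylbenzoate) | COC(=O)c1c(C)cc(O)cc1O | starting material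
2 | methyl 4-(benzyloxy)-2-hydroxy-6-methylbenzoate | COC(=O)c1c(C)cc(OCc2ccccc2)cc1O | intermediate
3 | methyl 4-(benzyloxy)-2-methoxy-6-methylbenzoate | COC(=O)c1c(C)cc(OCc2ccccc2)cc1OC | intermediate
4 | methyl 4-hydroxy-2-methoxy-6-methylbenzoate (ring A phenol) | COC(=O)c1c(C)cc(O)cc1OC | intermediate
5 | 2,2,6-trimethyl-4H-1,3-dioxin-4-one | CC1=CC(=O)OC(C)(C)O1 | starting material
6 | acetylketene (not isolated) | CC(=O)C=C=O | intermediate
7 | methyl 2-methoxy-6-methyl-4-(3-oxobutanoyloxy)benzoate | CC(=O)CC(=O)Oc1cc(C)c(C(=O)OC)c(OC)c1 | intermediate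
8 | methyl (E)-but-2-enoate | C/C=C/C(=O)OC | starting material
9 | Michael adduct, 1-[3-methoxy-4-(methoxycarbonyl)-5-methylphenyl] 5-methyl 2-acetyl-3-methylpentanedioate (not isolated; mixture of racemic diastereomers, present as its potassium enolate) | COC(=O)CC(C)C(C(C)=O)C(=O)Oc1cc(C)c(C(=O)OC)c(OC)c1 | intermediate
10 | methyl 2-methoxy-6-methyl-4-{[(1R*,6S*)-6-methyl-2,4-dioxocyclohexane-1-carbonyl]oxy}benzoate (racemic, trans; one enantiomer drawn) | C[C@H]1CC(=O)CC(=O)[C@@H]1C(=O)Oc1cc(C)c(C(=O)OC)c(OC)c1 | intermediate
11 | bromodione, methyl 4-{[3-bromo-6-methyl-2,4-dioxocyclohexane-1-carbonyl]oxy}-2-methoxy-6-methylbenzoate (not isolated; racemic, C1/C6 trans, C3 undefined) | C[C@H]1CC(=O)C(Br)C(=O)[C@@H]1C(=O)Oc1cc(C)c(C(=O)OC)c(OC)c1 | intermediate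
12 | methyl 4-[(2,4-dihydroxy-6-methylbenzoyl)oxy]-2-methoxy-6-methylbenzoate (ring A ester of orsellinic acid) | COC(=O)c1c(C)cc(OC(=O)c2c(C)cc(O)cc2O)cc1OC | intermediate
13 | methyl 2-hydroxy-4-methoxy-6-methylbenzoate (methyl everninate) | COC(=O)c1c(C)cc(OC)cc1O | intermediate
14 | methyl 2-(benzyloxy)-4-methoxy-6-methylbenzoate | COC(=O)c1c(C)cc(OC)cc1OCc1ccccc1 | intermediate
15 | 2-(benzyloxy)-4-methoxy-6-methylbenzoic acid | OC(=O)c1c(C)cc(OC)cc1OCc1ccccc1 | intermediate
16 | mixed anhydride, 2-(benzyloxy)-4-methoxy-6-methylbenzoic trifluoroacetic anhydride (not isolated) | COc1cc(C)c(C(=O)OC(=O)C(F)(F)F)c(OCc2ccccc2)c1 | intermediate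
17 | methyl 4-[(4-{[2-(benzyloxy)-4-methoxy-6-methylbenzoyl]oxy}-2-hydroxy-6-methylbenzoyl)oxy]-2-methoxy-6-methylbenzoate | COC(=O)c1c(C)cc(OC(=O)c2c(C)cc(OC(=O)c3c(C)cc(OC)cc3OCc3ccccc3)cc2O)cc1OC | intermediate
18 | methyl 4-[(4-{[2-(benzyloxy)-4-methoxy-6-methylbenzoyl]oxy}-2-methoxy-6-methylbenzoyl)oxy]-2-methoxy-6-methylbenzoate | COC(=O)c1c(C)cc(OC(=O)c2c(C)cc(OC(=O)c3c(C)cc(OC)cc3OCc3ccccc3)cc2OC)cc1OC | intermediate
19 | methyl 4-[(4-{[2-hydroxy-4-methoxy-6-methylbenzoyl]oxy}-2-methoxy-6-methylbenzoyl)oxy]-2-methoxy-6-methylbenzoate (CNP0362907.0) | COC(=O)c1c(C)cc(OC(=O)c2c(C)cc(OC(=O)c3c(C)cc(OC)cc3O)cc2OC)cc1OC | target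

Total step count: 12 steps.
Longest linear sequence: 9 steps (steps 1–6 and 10–12, from methyl orsellinate 1); the ring C acid 15 is made in a 3-step branch (steps 7–9).

Steps most likely to fail

Step 5 (key step). The enolate of the aryl acetoacetate may expel the ring A phenoxide by E1cB elimination, and the acetylketene so formed may self-condense or be captured by tert-butoxide. Alkoxide may also transesterify the aryl ester before the slow Claisen closure. The fallback gives up the annulation and makes the ring A–ring B ester by direct acylation; it sets out from 1 and 4 and comes back to the route at 12. Compound 1 is benzylated at both hydroxyls (excess BnBr, K2CO3, DMF, 80 °C) to methyl 2,4-bis(benzyloxy)-6-methylbenzoate F1. This is saponified (KOH, DMSO/H2O, 90 °C) to 2,4-bis(benzyloxy)-6-methylbenzoic acid F2 and converted with oxalyl chloride (cat. DMF, CH2Cl2) into 2,4-bis(benzyloxy)-6-methylbenzoyl chloride F3. The sodium phenoxide of 4 (NaH, THF, 0 °C) is acylated by F3 to methyl 4-{[2,4-bis(benzyloxy)-6-methylbenzoyl]oxy}-2-methoxy-6-methylbenzoate F4, and hydrogenolysis of both benzyl ethers (H2, Pd/C, EtOAc) gives 12.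

Step 6. Elimination of HBr from the bromodione may be incomplete, or the electron-rich resorcinol ring may be brominated further as it forms, leaving a mixture of oxidation and halogenation states. The fallback drives the bromination to a single end point and then removes the halogen; it sets out from 10 and comes back at 12. Excess Br2 (3 equiv, AcOH, rt) aromatises ring B and brominates both free ring positions to give methyl 4-[(3,5-dibromo-2,4-dihydroxy-6-methylbenzoyl)oxy]-2-methoxy-6-methylbenzoate F5. Hydrogenolysis of the two aryl bromides (H2, Pd/C, NaOAc, EtOAc) then gives 12; any bromine taken up by ring A would be removed in the same operation.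

Step 10. Acyl transfer from the doubly ortho-substituted mixed anhydride may be slow, so that reaction at the chelated C2 hydroxyl or at ring carbon, or acid-induced loss of the benzyl ether, competes. The fallback removes the need for selectivity by methylating before the second acylation; it sets out from 12 (with 15) and comes back at 18. Compound 12 is benzylated at the ring B C4 hydroxyl (BnBr 1 equiv, K2CO3, acetone) to methyl 4-{[4-(benzyloxy)-2-hydroxy-6-methylbenzoyl]oxy}-2-methoxy-6-methylbenzoate F6. This is methylated at C2 (MeI, K2CO3, acetone) to methyl 4-{[4-(benzyloxy)-2-methoxy-6-methylbenzoyl]oxy}-2-methoxy-6-methylbenzoate F7 and hydrogenolysed (H2, Pd/C, EtOAc) to methyl 4-[(4-hydroxy-2-methoxy-6-methylbenzoyl)oxy]-2-methoxy-6-methylbenzoate F8. Acid 15 is converted with oxalyl chloride (cat. DMF, CH2Cl2) into 2-(benzyloxy)-4-methoxy-6-methylbenzoyl chloride F9, which acylates the sodium phenoxide of F8 (NaH, THF, 0 °C to rt) to give 18.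

Further compounds
F1 | step 5 | methyl 2,4-bis(benzyloxy)-6-methylbenzoate | COC(=O)c1c(C)cc(OCc2ccccc2)cc1OCc1ccccc1
F2 | step 5 | 2,4-bis(benzyloxy)-6-methylbenzoic acid | OC(=O)c1c(C)cc(OCc2ccccc2)cc1OCc1ccccc1
F3 | step 5 | 2,4-bis(benzyloxy)-6-methylbenzoyl chloride | ClC(=O)c1c(C)cc(OCc2ccccc2)cc1OCc1ccccc1
F4 | step 5 | methyl 4-{[2,4-bis(benzyloxy)-6-methylbenzoyl]oxy}-2-methoxy-6-methylbenzoate | COC(=O)c1c(C)cc(OC(=O)c2c(C)cc(OCc3ccccc3)cc2OCc2ccccc2)cc1OC
F5 | step 6 | methyl 4-[(3,5-dibromo-2,4-dihydroxy-6-methylbenzoyl)oxy]-2-methoxy-6-methylbenzoate | COC(=O)c1c(C)cc(OC(=O)c2c(C)c(Br)c(O)c(Br)c2O)cc1OC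
F6 | step 10 | methyl 4-{[4-(benzyloxy)-2-hydroxy-6-methylbenzoyl]oxy}-2-methoxy-6-methylbenzoate | COC(=O)c1c(C)cc(OC(=O)c2c(C)cc(OCc3ccccc3)cc2O)cc1OC
F7 | step 10 | methyl 4-{[4-(benzyloxy)-2-methoxy-6-methylbenzoyl]oxy}-2-methoxy-6-methylbenzoate | COC(=O)c1c(C)cc(OC(=O)c2c(C)cc(OCc3ccccc3)cc2OC)cc1OC
F8 | step 10 | methyl 4-[(4-hydroxy-2-methoxy-6-methylbenzoyl)oxy]-2-methoxy-6-methylbenzoate | COC(=O)c1c(C)cc(OC(=O)c2c(C)cc(O)cc2OC)cc1OC
F9 | step 10 | 2-(benzyloxy)-4-methoxy-6-methylbenzoyl chloride | COc1cc(C)c(C(Cl)=O)c(OCc2ccccc2)c1
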